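**Strategy**

The C3–C3′-linked bis-lactone is opened at the ring A pyranone, so that C3–C4 and O1–C2 are made in one operation. The handle is C4: flanked by a para-hydroxylated phenyl ring and by ring A with its oxygen O1 ortho to it, C4 is the latent methide carbon of a para-quinone methide that carries its own lactonising phenol. A chiral carbene turns an α-chloroaldehyde already holding the complete ring B lactone (C3′, C4′) into an enolate, which adds to C4 and is then acylated by O1, setting C3 and C4 cis. The precursors are a bis-phenolic benzylic sulfone (quinone methide source) and the ring B chloroaldehyde; demethylation ends the route.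

Key step: step 11

**Remarks on the chemistry**

- Assumption: the (5aS,10bR) antipode of the aminoindanol-derived N-mesityl triazolium chloride is taken to give the 4R sense in both annulations; if the first annulation shows the opposite sense, the (5aR,10bS) salt is used in both.
- Descriptors: in the ring B intermediates the lactone centres are (3R,4R), also in the chloroaldehyde, where the chlorinated carbon outranks the lactone carbonyl. They are the same centres, unchanged in space, that are named 3′S,4′R once C3 of ring A is attached.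
- Precursor design: a benzylic hydroxyl is not expelled by a phenoxide at a useful rate under amine base, so each quinone methide is released from the corresponding p-tolyl sulfone. The benzylic diols are passed through without isolation.
- Catalyst-bound species of the carbene and enamine cycles are not numbered.

**Route**

Step 1
Reactants: 1 1,2,3,4-tetramethoxybenzene
Product: 4 2,3,4,5-tetramethoxyphenol, via aryllithium 2 (not isolated), via lithium aryltrimethoxyborate 3 (not isolated)
Conditions: n-BuLi, TMEDA, THF, 0 °C; B(OMe)3, −78 °C to rt; 30% H2O2, AcOH, 0 °C to rt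
Reagents that add atoms: hydrogen peroxide, OO
Why: Directed ortho-lithiation beside a methoxy group (the two free positions of 1 are equivalent), trapping as the borate and peroxide-induced aryl migration from boron to oxygen form a standard one-pot arene hydroxylation.

Step 2
Reactants: 4 2,3,4,5-tetramethoxyphenol; 5 4-(tert-butyldimethylsilyloxy)benzaldehyde
Product: 7 2-{[4-(tert-butyldimethylsilyloxy)phenyl](hydroxy)methyl}-3,4,5,6-tetramethoxyphenol (racemic), via bromomagnesium phenoxide 6 (not isolated)
Conditions: EtMgBr, Et2O, 0 °C; solvent changed to toluene; 5, rt; aq NH4Cl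
Reagents that add atoms: none
Why: Chelation-controlled ortho-hydroxyalkylation of a magnesium phenoxide delivers the magnesium-bound aldehyde through a six-membered transition state to the only free ring position of 6, the silyl ether being inert; the carbinol centre forms racemic, which is harmless because it is lost in step 5.

Step 3
Reactants: 7 2-{[4-(tert-butyldimethylsilyloxy)phenyl](hydroxy)methyl}-3,4,5,6-tetramethoxyphenol
Product: 9 2-[(4-hydroxyphenyl)(4-methylbenzenesulfonyl)methyl]-3,4,5,6-tetramethoxyphenol (racemic), via diol 8 (not isolated)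
Conditions: TBAF, AcOH, THF, 0 °C; then TolSO2Na, HCO2H, H2O, 0 °C to rt
Reagents that add atoms: sodium 4-methylbenzenesulfinate, Cc1ccc(cc1)S(=O)[O-].[Na+]
Why: Buffered fluoride desilylation is followed by SN1 substitution, in which the benzhydrol, activated by an ortho- and a para-hydroxyaryl group, ionises in aqueous formic acid and sulfinate captures the cation at sulfur, giving a crystalline sulfone whose sulfinate is a far better leaving group than hydroxide for the later base-triggered release of the quinone methide.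

Step 4
Reactants: 10 pent-4-enal
Product: 11 2-chloropent-4-enal (racemic)
Conditions: NCS, DL-proline (10 mol%), CH2Cl2, 0 °C to rt; pentane, filtration; used as a solution
Reagents that add atoms: N-chlorosuccinimide, ClN1C(=O)CCC1=O
Why: Enamine-catalysed α-chlorination of an aldehyde by NCS; the chloride centre is racemic and is destroyed in step 5.

Step 5
Reactants: 9 2-[(4-hydroxyphenyl)(4-methylbenzenesulfonyl)methyl]-3,4,5,6-tetramethoxyphenol; 11 2-chloropent-4-enal
Product: 13 (3R,4R)-4-(4-hydroxyphenyl)-5,6,7,8-tetramethoxy-3-(prop-2-enyl)chroman-2-one (3,4-cis), via quinone methide 12 (not isolated)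
Conditions: (5aS,10bR)-2-(2,4,6-trimethylphenyl)-5a,10b-dihydro-4H,6H-indeno[2,1-b][1,2,4]triazolo[4,3-d][1,4]oxazin-2-ium chloride (10 mol%), iPr2NEt (3 equiv), toluene, 4 Å MS, 0 °C to rt, 11 added slowly
Reagents that add atoms: none
Why: Carbene-catalysed formal [4+2] annulation, in which base-induced loss of sulfinate from 9 gives quinone methide 12, the (Z)-azolium enolate formed from 11 by loss of chloride adds 1,6 to the methide carbon and the ortho-phenoxide closes the lactone, the catalyst backbone fixing the enolate face (C3 R) and the closed, hydrogen-bonded addition placing allyl and aryl cis (C4 R).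

Step 6
Reactants: 13 (3R,4R)-4-(4-hydroxyphenyl)-5,6,7,8-tetramethoxy-3-(prop-2-enyl)chroman-2-one
Product: 14 (3R,4R)-5,6,7,8-tetramethoxy-4-(4-methoxyphenyl)-3-(prop-2-enyl)chroman-2-one
Conditions: MeI, Ag2O, MeCN, rt, dark
Reagents that add atoms: iodomethane, CI
Why: Silver oxide-mediated O-alkylation methylates the phenol without soluble base, so C3 and C4 of the cis lactone are not epimerised and the aryl ester is not opened.

Step 7
Reactants: 14 (3R,4R)-5,6,7,8-tetramethoxy-4-(4-methoxyphenyl)-3-(prop-2-enyl)chroman-2-one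
Product: 16 2-[(3R,4R)-5,6,7,8-tetramethoxy-4-(4-methoxyphenyl)-2-oxochroman-3-yl]acetaldehyde, via ozonide 15 (not isolated)
Conditions: O3, CH2Cl2, −78 °C, Sudan Red 7B end-point; then PPh3, −78 °C to rt
Reagents that add atoms: ozone, [O-][O+]=O
Why: Ozonolysis with reductive work-up, in which the terminal alkene reacts with ozone faster than the alkoxyarenes when ozone is dosed to a dye end-point, and no hydroxylated intermediate that could translactonise onto the aryl ester arises.

Step 8
Reactants: 16 2-[(3R,4R)-5,6,7,8-tetramethoxy-4-(4-methoxyphenyl)-2-oxochroman-3-yl]acetaldehyde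
Product: 17 2-chloro-2-[(3R,4R)-5,6,7,8-tetramethoxy-4-(4-methoxyphenyl)-2-oxochroman-3-yl]acetaldehyde (both epimers at the chlorinated carbon)
Conditions: NCS (1.05 equiv), L-proline (10 mol%), CH2Cl2, 0 °C; pentane–Et2O, filtration; used at once
Reagents that add atoms: N-chlorosuccinimide, ClN1C(=O)CCC1=O
Why: Enamine-catalysed α-chlorination with NCS touches only the aldehyde α-carbon under nearly neutral conditions, leaving C3 and C4 of the lactone intact; both chloride epimers are carried on because step 11 destroys that centre.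

Step 9
Reactants: 18 3,5-dimethoxyphenol; 5 4-(tert-butyldimethylsilyloxy)benzaldehyde
Product: 20 2-{[4-(tert-butyldimethylsilyloxy)phenyl](hydroxy)methyl}-3,5-dimethoxyphenol (racemic), via bromomagnesium phenoxide 19 (not isolated)
Conditions: EtMgBr, Et2O, 0 °C; solvent changed to toluene; 5 (1.0 equiv), rt; aq NH4Cl
Reagents that add atoms: none
Why: Chelation-controlled ortho-hydroxyalkylation of magnesium phenoxide 19 attacks C2 (equivalent to C6) next to the oxygen and not the para position C4, and the racemic carbinol centre is lost in step 11.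

Step 10
Reactants: 20 2-{[4-(tert-butyldimethylsilyloxy)phenyl](hydroxy)methyl}-3,5-dimethoxyphenol
Product: 22 2-[(4-hydroxyphenyl)(4-methylbenzenesulfonyl)methyl]-3,5-dimethoxyphenol (racemic), via diol 21 (not isolated)
Conditions: TBAF, AcOH, THF, 0 °C; then TolSO2Na (5 equiv), HCO2H, H2O, 0 °C
Reagents that add atoms: sodium 4-methylbenzenesulfinate, Cc1ccc(cc1)S(=O)[O-].[Na+]
Why: Same sequence as step 3 (fluoride desilylation, then SN1 sulfone formation), run cold and with excess sulfinate so that the cation is trapped at sulfur before the nucleophilic ring A of a second molecule can attack it.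

Step 11
Reactants: 22 2-[(4-hydroxyphenyl)(4-methylbenzenesulfonyl)methyl]-3,5-dimethoxyphenol; 17 2-chloro-2-[(3R,4R)-5,6,7,8-tetramethoxy-4-(4-methoxyphenyl)-2-oxochroman-3-yl]acetaldehyde
Product: 24 (3S,4R)-4-(4-hydroxyphenyl)-5,7-dimethoxy-3-[(3S,4R)-5,6,7,8-tetramethoxy-4-(4-methoxyphenyl)-2-oxochroman-3-yl]chroman-2-one, via quinone methide 23 (not isolated)
Conditions: (5aS,10bR)-2-(2,4,6-trimethylphenyl)-5a,10b-dihydro-4H,6H-indeno[2,1-b][1,2,4]triazolo[4,3-d][1,4]oxazin-2-ium chloride (15 mol%), iPr2NEt (3 equiv), toluene–CH2Cl2, 4 Å MS, −20 °C to rt, 17 added slowly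
Reagents that add atoms: none
Why: iPr2NEt deprotonates the 4-hydroxyphenyl group of 22, which expels p-toluenesulfinate to give quinone methide 23, while the carbene adds to the aldehyde of 17 and the resulting hydroxy-enamine loses chloride to give a (Z)-azolium enolate. The enolate carbon C3 attacks the methide carbon C4 (1,6-addition), which restores the aromatic 4-hydroxyphenyl ring, and the ring A phenoxide O1 then displaces the azolium at C2 (6-exo-trig acyl substitution), closing the pyranone and freeing the catalyst. The closest known reactions are the carbene-catalysed formal [4+2] annulations of azolium enolates from α-chloroaldehydes with ortho-hydroxyphenyl para-quinone methides and with oxodienes. C3 (S) should be set by the aminoindane backbone of the catalyst, which blocks one enolate face and is expected to override the neighbouring C3′ centre; C4 (R) should follow because the O1–H to enolate-oxygen hydrogen bond holds the methide in a closed, endo-like arrangement that leads to the 3,4-cis lactone, the symmetrical quinoid ring leaving no alkene geometry to blur this. The step needs carbene capture of the aldehyde to outrun loss of HCl across C3′, and C–C bond formation to outrun O-acylation of the phenols; the high electrophilicity of the α-chloroaldehyde, the hindered weak base, the slow release of 23 from the sulfone and the intramolecular lactonisation are what should secure this. C3′ and C4′ ride through as spectators.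

Step 12
Reactants: 24 (3S,4R)-4-(4-hydroxyphenyl)-5,7-dimethoxy-3-[(3S,4R)-5,6,7,8-tetramethoxy-4-(4-methoxyphenyl)-2-oxochroman-3-yl]chroman-2-one
Product: 25 (3S,4R)-5,7-dihydroxy-4-(4-hydroxyphenyl)-3-[(3S,4R)-5,6,7,8-tetrahydroxy-4-(4-hydroxyphenyl)-2-oxochroman-3-yl]chroman-2-one
Conditions: BBr3 (12 equiv), CH2Cl2, argon, −78 to 0 °C; degassed ice-water
Reagents that add atoms: none
Why: Lewis acid ether cleavage, in which boron tribromide complexes each methoxy oxygen and bromide removes the methyl group, whereas the aryl lactones and the four sp3 centres should persist at or below 0 °C and exclusion of air protects the tetrahydroxylated ring B.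

**Compound list**

1 | 1,2,3,4-tetramethoxybenzene | COc1ccc(OC)c(OC)c1OC | starting material
2 | (2,3,4,5-tetramethoxyphenyl)lithium | [Li]c1cc(OC)c(OC)c(OC)c1OC | intermediate
3 | lithium trimethoxy(2,3,4,5-tetramethoxyphenyl)borate | [Li+].CO[B-](OC)(OC)c1cc(OC)c(OC)c(OC)c1OC | intermediate
4 | 2,3,4,5-tetramethoxyphenol | COc1cc(O)c(OC)c(OC)c1OC | intermediate
5 | 4-(tert-butyldimethylsilyloxy)benzaldehyde | CC(C)(C)[Si](C)(C)Oc1ccc(C=O)cc1 | starting material
6 | bromomagnesium 2,3,4,5-tetramethoxyphenoxide | COc1cc(O[Mg]Br)c(OC)c(OC)c1OC | intermediate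
7 | 2-{[4-(tert-butyldimethylsilyloxy)phenyl](hydroxy)methyl}-3,4,5,6-tetramethoxyphenol (racemic) | COc1c(O)c(C(O)c2ccc(O[Si](C)(C)C(C)(C)C)cc2)c(OC)c(OC)c1OC | intermediate
8 | 2-[hydroxy(4-hydroxyphenyl)methyl]-3,4,5,6-tetramethoxyphenol (racemic) | COc1c(O)c(C(O)c2ccc(O)cc2)c(OC)c(OC)c1OC | intermediate
9 | 2-[(4-hydroxyphenyl)(4-methylbenzenesulfonyl)methyl]-3,4,5,6-tetramethoxyphenol (racemic) | COc1c(O)c(C(c2ccc(O)cc2)S(=O)(=O)c2ccc(C)cc2)c(OC)c(OC)c1OC | intermediate
10 | pent-4-enal | C=CCCC=O | starting material
11 | 2-chloropent-4-enal (racemic) | C=CCC(Cl)C=O | intermediate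
12 | 4-[(2-hydroxy-3,4,5,6-tetramethoxyphenyl)methylidene]cyclohexa-2,5-dien-1-one | COc1c(O)c(C=C2C=CC(=O)C=C2)c(OC)c(OC)c1OC | intermediate
13 | (3R,4R)-4-(4-hydroxyphenyl)-5,6,7,8-tetramethoxy-3-(prop-2-enyl)chroman-2-one | C=CC[C@H]1C(=O)Oc2c(OC)c(OC)c(OC)c(OC)c2[C@H]1c1ccc(O)cc1 | intermediate
14 | (3R,4R)-5,6,7,8-tetramethoxy-4-(4-methoxyphenyl)-3-(prop-2-enyl)chroman-2-one | C=CC[C@H]1C(=O)Oc2c(OC)c(OC)c(OC)c(OC)c2[C@H]1c1ccc(OC)cc1 | intermediate
15 | (3R,4R)-5,6,7,8-tetramethoxy-4-(4-methoxyphenyl)-3-(1,2,4-trioxolan-3-ylmethyl)chroman-2-one (mixture at the trioxolane carbon) | C1OC(C[C@H]2C(=O)Oc3c(OC)c(OC)c(OC)c(OC)c3[C@H]2c2ccc(OC)cc2)OO1 | intermediate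
16 | 2-[(3R,4R)-5,6,7,8-tetramethoxy-4-(4-methoxyphenyl)-2-oxochroman-3-yl]acetaldehyde | O=CC[C@H]1C(=O)Oc2c(OC)c(OC)c(OC)c(OC)c2[C@H]1c1ccc(OC)cc1 | intermediate
17 | 2-chloro-2-[(3R,4R)-5,6,7,8-tetramethoxy-4-(4-methoxyphenyl)-2-oxochroman-3-yl]acetaldehyde (both epimers at the chlorinated carbon) | O=CC(Cl)[C@H]1C(=O)Oc2c(OC)c(OC)c(OC)c(OC)c2[C@H]1c1ccc(OC)cc1 | intermediate
18 | 3,5-dimethoxyphenol | COc1cc(O)cc(OC)c1 | starting material
19 | bromomagnesium 3,5-dimethoxyphenoxide | COc1cc(O[Mg]Br)cc(OC)c1 | intermediate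
20 | 2-{[4-(tert-butyldimethylsilyloxy)phenyl](hydroxy)methyl}-3,5-dimethoxyphenol (racemic) | COc1cc(O)c(C(O)c2ccc(O[Si](C)(C)C(C)(C)C)cc2)c(OC)c1 | intermediate
21 | 2-[hydroxy(4-hydroxyphenyl)methyl]-3,5-dimethoxyphenol (racemic) | COc1cc(O)c(C(O)c2ccc(O)cc2)c(OC)c1 | intermediate
22 | 2-[(4-hydroxyphenyl)(4-methylbenzenesulfonyl)methyl]-3,5-dimethoxyphenol (racemic) | COc1cc(O)c(C(c2ccc(O)cc2)S(=O)(=O)c2ccc(C)cc2)c(OC)c1 | intermediate
23 | 4-[(2-hydroxy-4,6-dimethoxyphenyl)methylidene]cyclohexa-2,5-dien-1-one | COc1cc(O)c(C=C2C=CC(=O)C=C2)c(OC)c1 | intermediate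
24 | (3S,4R)-4-(4-hydroxyphenyl)-5,7-dimethoxy-3-[(3S,4R)-5,6,7,8-tetramethoxy-4-(4-methoxyphenyl)-2-oxochroman-3-yl]chroman-2-one | O=C1Oc2cc(OC)cc(OC)c2[C@@H](c2ccc(O)cc2)[C@H]1[C@H]1C(=O)Oc2c(OC)c(OC)c(OC)c(OC)c2[C@H]1c1ccc(OC)cc1 | intermediate
25 | (3S,4R)-5,7-dihydroxy-4-(4-hydroxyphenyl)-3-[(3S,4R)-5,6,7,8-tetrahydroxy-4-(4-hydroxyphenyl)-2-oxochroman-3-yl]chroman-2-one | O=C1Oc2cc(O)cc(O)c2[C@@H](c2ccc(O)cc2)[C@H]1[C@H]1C(=O)Oc2c(O)c(O)c(O)c(O)c2[C@H]1c1ccc(O)cc1 | target

**Step count**

Total: 12 steps. Longest linear sequence: 9 steps (1, 2, 3, 5, 6, 7, 8, 11, 12).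

**Steps most likely to fail, with fallbacks**

Step 11. The acyl azolium may be intercepted by the free phenols before C–C bond formation, the phenoxide of 22 may be C-alkylated by quinone methide 23, or the stepwise addition may give a poor cis ratio against the existing C3′ centre. The fallback sets out from 20 and 17 and comes back at 24. The silyl ether is kept, and 20 is converted directly with TolSO2Na in aqueous HCO2H into 2-{[4-(tert-butyldimethylsilyloxy)phenyl](4-methylbenzenesulfonyl)methyl}-3,5-dimethoxyphenol F1. With K2CO3 and the same triazolium chloride, the ring A phenoxide of F1 expels sulfinate to give the ortho-quinone methide 6-{[4-(tert-butyldimethylsilyloxy)phenyl]methylidene}-3,5-dimethoxycyclohexa-2,4-dien-1-one F2 in the flask. F2 should be taken up by the azolium enolate from 17 in a carbene-catalysed endo hetero-Diels–Alder [4+2] across O1=C8a–C4a=C4, giving the silyl ether of 24, (3S,4R)-4-[4-(tert-butyldimethylsilyloxy)phenyl]-5,7-dimethoxy-3-[(3S,4R)-5,6,7,8-tetramethoxy-4-(4-methoxyphenyl)-2-oxochroman-3-yl]chroman-2-one F3. TBAF buffered with AcOH then returns 24. In this variant only the lactonising phenol is free, no aryl oxide is released, and both bonds form in one cis-selective cycloaddition.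

Step 5. The first annulation may give low enantio- or cis-selectivity, or the liberated unhindered phenol of 13 may be acylated by excess acyl azolium. The fallback sets out from 4 (through 6) and 11 and comes back at 14. Phenoxide 6 is hydroxyalkylated with commercial 4-methoxybenzaldehyde to give 2-[hydroxy(4-methoxyphenyl)methyl]-3,4,5,6-tetramethoxyphenol F4, which TolSO2Na in aqueous HCO2H converts into 2-[(4-methoxyphenyl)(4-methylbenzenesulfonyl)methyl]-3,4,5,6-tetramethoxyphenol F5. K2CO3 and the triazolium chloride release the ortho-quinone methide 6-[(4-methoxyphenyl)methylidene]-2,3,4,5-tetramethoxycyclohexa-2,4-dien-1-one F6, which undergoes the carbene-catalysed hetero-Diels–Alder annulation with the enolate from 11. Because the para oxygen is methylated from the outset, this gives 14 directly and step 6 falls away.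

Step 8. Over-chlorination, amine-promoted loss of HCl across C3 of the lactone, or opening of the aryl lactone by the secondary amine may erode a chloride that cannot be purified. The fallback sets out from 16 and comes back at 24. Aldehyde 16 is α-oxygenated with N-methyl-O-(4-nitrobenzoyl)hydroxylamine hydrochloride (condensation, then [3,3]-sigmatropic shift; THF, rt to 50 °C), without an amine catalyst, to give 2-oxo-1-[(3S,4R)-5,6,7,8-tetramethoxy-4-(4-methoxyphenyl)-2-oxochroman-3-yl]ethyl 4-nitrobenzoate F7. This can be chromatographed and stored. Under the conditions of step 11 it should give the same azolium enolate by loss of 4-nitrobenzoate, a poorer leaving group for elimination than chloride, and so 24.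

**Further compounds**

F1 | step 11 | 2-{[4-(tert-butyldimethylsilyloxy)phenyl](4-methylbenzenesulfonyl)methyl}-3,5-dimethoxyphenol (racemic) | COc1cc(O)c(C(c2ccc(O[Si](C)(C)C(C)(C)C)cc2)S(=O)(=O)c2ccc(C)cc2)c(OC)c1
F2 | step 11 | 6-{[4-(tert-butyldimethylsilyloxy)phenyl]methylidene}-3,5-dimethoxycyclohexa-2,4-dien-1-one | COC1=CC(=O)C(=Cc2ccc(O[Si](C)(C)C(C)(C)C)cc2)C(OC)=C1
F3 | step 11 | (3S,4R)-4-[4-(tert-butyldimethylsilyloxy)phenyl]-5,7-dimethoxy-3-[(3S,4R)-5,6,7,8-tetramethoxy-4-(4-methoxyphenyl)-2-oxochroman-3-yl]chroman-2-one | O=C1Oc2cc(OC)cc(OC)c2[C@@H](c2ccc(O[Si](C)(C)C(C)(C)C)cc2)[C@H]1[C@H]1C(=O)Oc2c(OC)c(OC)c(OC)c(OC)c2[C@H]1c1ccc(OC)cc1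
F4 | step 5 | 2-[hydroxy(4-methoxyphenyl)methyl]-3,4,5,6-tetramethoxyphenol (racemic) | COc1c(O)c(C(O)c2ccc(OC)cc2)c(OC)c(OC)c1OC
F5 | step 5 | 2-[(4-methoxyphenyl)(4-methylbenzenesulfonyl)methyl]-3,4,5,6-tetramethoxyphenol (racemic) | COc1c(O)c(C(c2ccc(OC)cc2)S(=O)(=O)c2ccc(C)cc2)c(OC)c(OC)c1OC
F6 | step 5 | 6-[(4-methoxyphenyl)methylidene]-2,3,4,5-tetramethoxycyclohexa-2,4-dien-1-one | COC1=C(OC)C(=O)C(=Cc2ccc(OC)cc2)C(OC)=C1OC
F7 | step 8 | 2-oxo-1-[(3S,4R)-5,6,7,8-tetramethoxy-4-(4-methoxyphenyl)-2-oxochroman-3-yl]ethyl 4-nitrobenzoate (both epimers at the acyloxy carbon) | O=CC(OC(=O)c1ccc(cc1)[N+](=O)[O-])[C@H]1C(=O)Oc2c(OC)c(OC)c(OC)c(OC)c2[C@H]1c1ccc(OC)cc1
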